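## The problem

The target 15 is a (2S)-flavanone. Ring A carries methoxy groups at C5 and C7 and a free hydroxyl at C6, and is fused through C4a and C8a to the dihydropyranone ring C (O1, C2, C3, C4=O). C2 bears the 3,4-dimethoxyphenyl ring B.

C2 is the only stereocentre, so nothing in the molecule can relay chirality to it. It must be set by a catalyst and then shielded from every later step.

The centre is fragile in two ways. Its oxygen is an aryloxide β to the C4 ketone, so base opens ring C by E1cB to the 2'-hydroxychalcone and recloses it racemic. Acid can ionise the C2–O1 bond, helped by the para-methoxy group of ring B.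

Ring A has three adjacent oxygens of which only the middle one is free. The C6 hydroxyl must therefore be distinguished from the start and unmasked without Lewis acids, which would remove the C5 methyl ether peri to the carbonyl. The pattern (hydroxyl flanked by two methoxy groups) is that of syringaldehyde, so ring A is best bought and ring C built onto it.

The enabling feature is the two-carbon bridge C3–C4. C3 hangs on the ether carbon C2, and C4 hangs on C4a, which is ortho to O1. Drawn as a C3=C4 alkene, each carbon can come from a vinyl group, one on a branched allylic aryl ether and one on the arene. Because C4 is benzylic to electron-rich ring A, its oxygen can be added afterwards with Markovnikov selectivity, and the ketone revealed only in the last, base-free steps.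

## Retrosynthesis

**15 back to 12 (functional group changes at C6 and C4).** The C6 hydroxyl is masked as a benzyl ether (14), which survives all earlier steps and leaves by neutral hydrogenolysis. The ketone of 14 comes from the benzylic alcohol 13, and 13 from hydration of the C3=C4 alkene of the 2-aryl-2H-chromene 12. Only the C4–O bond is cut here. Hydrogen-atom-transfer hydration must put oxygen on C4, which the benzylic radical ensures, and must leave the C2–H alone.

**12 back to 11 (C3=C4, ring C).** Cutting the alkene gives the diene 11, an aryl ether with a vinyl group on C2 and a vinyl group on C4a. Closing O1–C2 by oxa-Michael addition would run through the chalcone that racemises the product. Closing C4–C4a by acylation needs acid strong enough to ionise C2–O1. Metathesis is neutral and touches neither the C2–H nor the C2–O bond. The precursor is acyclic at ring C and has the single stereocentre already in place. The forward reaction must close a six-membered ring from two monosubstituted alkenes without moving the allyl double bond.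

**11 back to 6 and 10 (O1–C2, the stereocentre).** Cutting the ether bond gives the 2-vinylphenol 6 and the linear cinnamyl carbonate 10. Iridium-catalysed allylic etherification makes the O1–C2 bond, the C2 stereocentre and the vinyl group on C2 in one step from an achiral electrophile. A Mitsunobu coupling of a preformed 1-arylallyl alcohol would leak through an allyl cation. The vinylphenol 6 is preferred over the salicylaldehyde 5 as nucleophile because its aryloxide is more nucleophilic and a poorer leaving group, which limits re-ionisation of the product. The forward reaction must be branch-selective and enantioselective with an electron-rich cinnamyl unit.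

**6 back to 1 (ring A).** The vinyl group of 6 comes from the formyl group of 5 by Wittig methylenation. The formyl group of 5 is put ortho to the hydroxyl of phenol 4, whose two free positions are equivalent by symmetry, so there is no regiochemical question. Phenol 4 comes from aldehyde 2 by Baeyer–Villiger oxidation, which turns the formyl carbon of syringaldehyde into what becomes O1. Aldehyde 2 is the benzyl ether of syringaldehyde 1. The oxygen pattern of ring A is thus taken from 1 unchanged.

**10 back to 7 (ring B fragment).** Carbonate 10 comes from cinnamyl alcohol 9 and methyl chloroformate, and 9 from reduction of (E)-3,4-dimethoxycinnamic acid 7. The E alkene is kept throughout.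

## Roads not taken

**Alternative 1: ring A built last by a biomimetic Claisen cyclisation.** The cut is C4a–C5. Ring A is unravelled into a β-keto ester side chain on an (S)-2-aryl-dihydropyranone, methyl 2-(benzyloxy)-4-[(6S)-6-(3,4-dimethoxyphenyl)-4-oxo-5,6-dihydro-4H-pyran-2-yl]-3-oxobutanoate A2. Treatment with Mg(OMe)2 in methanol would make the extended enolate attack the ester through C4a; enolisation then aromatises ring A to the 5,7-dihydroxyflavanone A1.
- Merits: the oxygen pattern of ring A follows from the positions of the chain carbonyls, no arene substitution is needed, and the ketone at C4 is present from the start. On those two points it is cleaner than the chosen plan, which must place the C4 oxygen by a separate hydration.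
- Weak points: it builds, over many steps, a ring that can be bought with the correct pattern. A2 has several enolisable sites and can close through oxygen instead of carbon. The basic cyclisation medium can open the pyranone by β-elimination at C2. A1 then needs both phenols methylated, the chelated C5 hydroxyl only under basic forcing conditions that open the flavanone to the chalcone and racemise C2.
- Comparison: the chosen plan has the methyl ethers in place from syringaldehyde and a base-free endgame, and is clearly shorter.

**Alternative 2: ring C closed by palladium aryl–oxygen coupling.** The cut is O1–C8a. The (S)-benzylic alcohol of the bromo diol monosilyl ether A4 would couple with the ortho bromide through a palladium alkoxide (Pd(OAc)2, bulky biaryl di-tert-butylphosphine, Cs2CO3) to give the C4-silyloxyflavan A3.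
- Merits: C2 is made as a plain secondary benzylic alcohol, a stereocentre that is easy to set. The coupling does not touch the carbinol C–O bond, so it proceeds with retention. The C4 oxygen is in place from the aldol-type assembly, and no flavene is handled. In configurational security of C2 during ring closure and in placing the C4 oxygen, this road is better than the chosen one.
- Weak points: the bromide sits on a trialkoxy arene and adds slowly to palladium. The palladium alkoxide of a secondary benzylic alcohol can lose β-hydride, giving a ketone and reduced arene. A4 needs two controlled carbinol centres and selective silylation of one of two benzylic alcohols, and the C4 centre is then destroyed by oxidation. Desilylation, oxidation and debenzylation follow.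
- Comparison: the step count is similar to or higher than the chosen plan. The chosen plan makes only one stereocentre, catalytically, needs one protecting group, and draws the C3–C4 bridge from two vinyl groups.

**Alternative 3: ortho-quinone methide hetero-Diels–Alder reaction.** The cuts are O1–C2 and C3–C4 together. Salicylaldehyde 5 (the same aldehyde the chosen route passes through), trimethyl orthoformate and a chiral Brønsted acid would generate a methoxy-substituted ortho-quinone methide. This adds 3,4-dimethoxystyrene A6 to give the cis-4-methoxyflavan A5.
- Merits: it is the most convergent road. Two bonds and ring C form in one step from 5 and a commercial styrene, the polarity of the partners fixes the regiochemistry, and C4 arrives oxygenated. It would be several steps shorter than the chosen plan, and that advantage is real.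
- Weak points: the reactive species is close to an aryl oxocarbenium ion with no directing handle other than its counter-anion. With so electron-rich a styrene the addition is likely stepwise through a benzylic cation, which loosens both enantio- and diastereocontrol. A6 oligomerises under acid. The C2–O1 bond of A5 can ionise under the same acid. Converting the C4 methyl ether to the ketone must discriminate between two benzylic ether positions, C4 and C2.
- Comparison: the chosen plan is longer, but its stereocentre rests on a catalyst class established for branched allylic aryl ethers, and its ring closure and endgame are neutral.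

Key step: step 8

Assumption: the (Sa,Sc,Sc) antipode of the binaphthol-derived N,N-bis(1-phenylethyl)phosphoramidite is taken to give the (S) ether 11, by analogy with simple cinnamyl carbonates and aryloxides; if the analogy fails, the mirror-image ligand is used and nothing else changes.

## Steps

Step 1
Reactants: 1 syringaldehyde (4-hydroxy-3,5-dimethoxybenzaldehyde)
Product: 2 4-(benzyloxy)-3,5-dimethoxybenzaldehyde
Conditions: BnBr, K2CO3, DMF, 60 °C
Reagents that add atoms: benzyl bromide, BrCc1ccccc1
Why: Williamson etherification of the only phenol; the benzyl ether distinguishes the future C6 oxygen from the two methyl ethers and survives every step up to the final hydrogenolysis.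

Step 2
Reactants: 2 4-(benzyloxy)-3,5-dimethoxybenzaldehyde
Product: 4 4-(benzyloxy)-3,5-dimethoxyphenol, via 4-(benzyloxy)-3,5-dimethoxyphenyl formate 3 (not isolated)
Conditions: mCPBA, CH2Cl2, rt; then K2CO3 (cat.), MeOH, rt
Reagents that add atoms: meta-chloroperoxybenzoic acid, OOC(=O)c1cccc(Cl)c1
Why: Baeyer–Villiger oxidation with migration of the electron-rich aryl group gives the aryl formate, which methanolysis cleaves to the phenol; the new oxygen becomes O1 of the target.

Step 3
Reactants: 4 4-(benzyloxy)-3,5-dimethoxyphenol
Product: 5 3-(benzyloxy)-6-hydroxy-2,4-dimethoxybenzaldehyde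
Conditions: MgCl2, Et3N, (CH2O)n, MeCN, reflux; aq. HCl work-up
Reagents that add atoms: paraformaldehyde (as formaldehyde), C=O
Why: Magnesium-mediated ortho-formylation (Casnati–Skattebøl) delivers formaldehyde to the carbon ortho to the phenoxide through a magnesium chelate; the two free ring positions are equivalent, so only one product can form.

Step 4
Reactants: 5 3-(benzyloxy)-6-hydroxy-2,4-dimethoxybenzaldehyde
Product: 6 4-(benzyloxy)-2-ethenyl-3,5-dimethoxyphenol
Conditions: Ph3PCH3Br (3 equiv), KOt-Bu (3 equiv), THF, 0 °C to rt; pH 7 work-up, product used promptly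
Reagents that add atoms: methyltriphenylphosphonium bromide, C[P+](c1ccccc1)(c1ccccc1)c1ccccc1.[Br-]
Why: Wittig methylenation of a salicylaldehyde with excess ylide, the first equivalent serving to deprotonate the phenol; this is the standard route to 2-vinylphenols and installs the C4 carbon as a terminal alkene.

Step 5
Reactants: 7 (E)-3,4-dimethoxycinnamic acid
Product: 9 (E)-3-(3,4-dimethoxyphenyl)prop-2-en-1-ol, via ethyl (E)-3-(3,4-dimethoxyphenyl)acryloyl carbonate 8 (not isolated)
Conditions: ClCO2Et, Et3N, THF, −10 °C; then NaBH4, H2O, 0 °C
Reagents that add atoms: ethyl chloroformate, CCOC(=O)Cl (its atoms appear only in 8 and are lost on reduction to 9)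
Why: Activation as the mixed carbonic anhydride followed by borohydride reduction gives the allylic alcohol by 1,2-reduction only, keeping the E alkene.

Step 6
Reactants: 9 (E)-3-(3,4-dimethoxyphenyl)prop-2-en-1-ol
Product: 10 (E)-3-(3,4-dimethoxyphenyl)allyl methyl carbonate
Conditions: ClCO2Me, pyridine, CH2Cl2, 0 °C
Reagents that add atoms: methyl chloroformate, COC(=O)Cl
Why: Acylation of the primary allylic alcohol; the methyl carbonate is the usual leaving group for iridium-catalysed allylic substitution.

Step 7
Reactants: 6 4-(benzyloxy)-2-ethenyl-3,5-dimethoxyphenol; 10 (E)-3-(3,4-dimethoxyphenyl)allyl methyl carbonate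
Product: 11 (S)-2-(benzyloxy)-5-{[1-(3,4-dimethoxyphenyl)prop-2-en-1-yl]oxy}-1,3-dimethoxy-4-vinylbenzene
Conditions: 6, LiN(SiMe3)2, THF, 0 °C; then [Ir(cod)Cl]2 (2 mol%), (Sa,Sc,Sc)-O,O'-(1,1'-binaphthyl-2,2'-diyl) N,N-bis(1-phenylethyl)phosphoramidite (4 mol%, catalyst preactivated with n-PrNH2), 10, THF, rt; stopped at full conversion of 10
Reagents that add atoms: none
Why: Iridium-catalysed asymmetric allylic etherification: the cyclometalated iridium phosphoramidite complex ionises 10 to a π-allyl intermediate and the lithium aryloxide attacks the aryl-bearing terminus anti to the metal, giving the branched ether. The chiral ligand fixes which face of the allyl unit is bound and so sets C2 as (S). The electron-rich aryloxide of 6 is a good nucleophile and a poor leaving group, which limits re-ionisation of the product.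

Step 8
Reactants: 11 (S)-2-(benzyloxy)-5-{[1-(3,4-dimethoxyphenyl)prop-2-en-1-yl]oxy}-1,3-dimethoxy-4-vinylbenzene
Product: 12 (S)-6-(benzyloxy)-2-(3,4-dimethoxyphenyl)-5,7-dimethoxy-2H-chromene
Conditions: second-generation Grubbs catalyst RuCl2(=CHPh)(H2IMes)(PCy3) (5 mol%), 1,4-benzoquinone (10 mol%), CH2Cl2 (0.01 M), 40 °C, dark
Reagents that add atoms: none
Why: The ruthenium benzylidene engages one terminal alkene of 11 by [2+2] cycloaddition and cycloreversion to give a substrate-bound carbene; at the styrene terminus this is an ortho-alkoxybenzylidene chelate that remains active. The carbene adds to the second alkene within the molecule, and cycloreversion of the ruthenacyclobutane releases 12 and Ru=CH2, which re-enters the cycle while ethylene escapes and drives the reaction. The closest known reaction type is the ring-closing metathesis of 2-vinylaryl allyl ethers, including branched 1-arylallyl ethers, to 2H-chromenes. Ring C closes as a six-membered ring from a 1,7-diene, with C3 and C4 as the two internal alkene carbons, so the new double bond is necessarily cis and endocyclic. No stereocentre is created, and C2 is carried through because neither its C–H nor its C–O bond takes part in the carbene chemistry. The step needs ring closure to win over cross-metathesis and over double-bond migration: the ortho relationship through O1–C8a–C4a holds the two vinyl groups within reach, high dilution disfavours dimers, and benzoquinone intercepts ruthenium hydrides that would move the allyl double bond onto C2 and erase the stereocentre. Neutral aprotic conditions at 40 °C in the dark protect the ionisable C2–O1 bond and the light-sensitive chromene.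

Step 9
Reactants: 12 (S)-6-(benzyloxy)-2-(3,4-dimethoxyphenyl)-5,7-dimethoxy-2H-chromene
Product: 13 (2S)-6-(benzyloxy)-2-(3,4-dimethoxyphenyl)-5,7-dimethoxychroman-4-ol (both C4 epimers)
Conditions: Co(acac)2 (20 mol%), PhSiH3 (2 equiv), O2 (1 atm), THF, 0 °C to rt, dark; filtered through Et3N-deactivated silica and used at once
Reagents that add atoms: dioxygen, O=O
Why: Mukaiyama hydration: hydrogen-atom transfer from a cobalt hydride to C3 gives the C4 radical stabilised by ring A, which captures O2, and the silane reduces the peroxide to the alcohol, so oxygen ends on C4 only. The new C4 centre is not controlled and need not be, since both epimers give the same ketone; C2 is not involved.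

Step 10
Reactants: 13 (2S)-6-(benzyloxy)-2-(3,4-dimethoxyphenyl)-5,7-dimethoxychroman-4-ol
Product: 14 (S)-6-(benzyloxy)-2-(3,4-dimethoxyphenyl)-5,7-dimethoxychroman-4-one
Conditions: Pr4N[RuO4] (5 mol%), N-methylmorpholine N-oxide, 4 Å MS, CH2Cl2, rt
Reagents that add atoms: none
Why: Ley–Griffith oxidation of a secondary benzylic alcohol under non-acidic conditions, which suits an alcohol that ionises easily at C4; the medium is too weakly basic to open the flavanone, so C2 stays (S).

Step 11
Reactants: 14 (S)-6-(benzyloxy)-2-(3,4-dimethoxyphenyl)-5,7-dimethoxychroman-4-one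
Product: 15 (S)-2-(3,4-dimethoxyphenyl)-6-hydroxy-5,7-dimethoxychroman-4-one
Conditions: H2 (1 atm), Pd/C (10%), EtOAc, rt; stopped at consumption of 14
Reagents that add atoms: none
Why: Hydrogenolysis of the aryl benzyl ether under neutral conditions, a standard way to unmask benzyl-protected flavanones; the primary O-benzyl bond cleaves faster than the cyclic C2–O1 bond or the aryl ketone is reduced, and no acid or base touches C2 or the C5 methyl ether.

## Compound list

1 | syringaldehyde (4-hydroxy-3,5-dimethoxybenzaldehyde) | COc1cc(C=O)cc(OC)c1O | starting material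
2 | 4-(benzyloxy)-3,5-dimethoxybenzaldehyde | COc1cc(C=O)cc(OC)c1OCc1ccccc1 | intermediate
3 | 4-(benzyloxy)-3,5-dimethoxyphenyl formate | O=COc1cc(OC)c(OCc2ccccc2)c(OC)c1 | intermediate
4 | 4-(benzyloxy)-3,5-dimethoxyphenol | Oc1cc(OC)c(OCc2ccccc2)c(OC)c1 | intermediate
5 | 3-(benzyloxy)-6-hydroxy-2,4-dimethoxybenzaldehyde | O=Cc1c(O)cc(OC)c(OCc2ccccc2)c1OC | intermediate
6 | 4-(benzyloxy)-2-ethenyl-3,5-dimethoxyphenol | C=Cc1c(O)cc(OC)c(OCc2ccccc2)c1OC | intermediate
7 | (E)-3,4-dimethoxycinnamic acid | COc1ccc(/C=C/C(=O)O)cc1OC | starting material
8 | ethyl (E)-3-(3,4-dimethoxyphenyl)acryloyl carbonate | CCOC(=O)OC(=O)/C=C/c1ccc(OC)c(OC)c1 | intermediate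
9 | (E)-3-(3,4-dimethoxyphenyl)prop-2-en-1-ol | COc1ccc(/C=C/CO)cc1OC | intermediate
10 | (E)-3-(3,4-dimethoxyphenyl)allyl methyl carbonate | COC(=O)OC/C=C/c1ccc(OC)c(OC)c1 | intermediate
11 | (S)-2-(benzyloxy)-5-{[1-(3,4-dimethoxyphenyl)prop-2-en-1-yl]oxy}-1,3-dimethoxy-4-vinylbenzene | C=C[C@H](Oc1cc(OC)c(OCc2ccccc2)c(OC)c1C=C)c1ccc(OC)c(OC)c1 | intermediate
12 | (S)-6-(benzyloxy)-2-(3,4-dimethoxyphenyl)-5,7-dimethoxy-2H-chromene | COc1ccc([C@@H]2C=Cc3c(cc(OC)c(OCc4ccccc4)c3OC)O2)cc1OC | intermediate
13 | (2S)-6-(benzyloxy)-2-(3,4-dimethoxyphenyl)-5,7-dimethoxychroman-4-ol, both C4 epimers | COc1ccc([C@@H]2CC(O)c3c(cc(OC)c(OCc4ccccc4)c3OC)O2)cc1OC | intermediate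
14 | (S)-6-(benzyloxy)-2-(3,4-dimethoxyphenyl)-5,7-dimethoxychroman-4-one | COc1ccc([C@@H]2CC(=O)c3c(cc(OC)c(OCc4ccccc4)c3OC)O2)cc1OC | intermediate
15 | (S)-2-(3,4-dimethoxyphenyl)-6-hydroxy-5,7-dimethoxychroman-4-one | COc1ccc([C@@H]2CC(=O)c3c(cc(OC)c(O)c3OC)O2)cc1OC | target

## Step count and least certain steps

Total step count: 11. Longest linear sequence: 9 steps (steps 1 to 4, then 7 to 11); steps 5 and 6 form the ring-B branch.

**Step 8 (key step).** The main risks are migration of the allyl double bond onto C2 through ruthenium hydrides, which would destroy the stereocentre. Ionisation of the doubly activated C2–O1 bond at the metal is a second risk. Slow turnover is a third: both alkenes are hindered and the styrene can hold the catalyst as a chelate, which lets intermolecular metathesis compete. The fallback gives up ring closure through C3=C4 and makes C2–aryl last. It sets out from phenol 4. Ortho-acetylation (AcOH, BF3·OEt2, warm) would give 1-[3-(benzyloxy)-6-hydroxy-2,4-dimethoxyphenyl]ethan-1-one F1. Condensation with N,N-dimethylformamide dimethyl acetal would give the enaminone (E)-1-[3-(benzyloxy)-6-hydroxy-2,4-dimethoxyphenyl]-3-(dimethylamino)prop-2-en-1-one F2. Cyclisation with HCl in CH2Cl2 would give 6-(benzyloxy)-5,7-dimethoxy-4H-chromen-4-one F3. Palladium-catalysed asymmetric conjugate addition of 3,4-dimethoxyphenylboronic acid (Pd(OCOCF3)2, the t-BuPyOX antipode that gives the (S) product, NH4PF6, H2O, ClCH2CH2Cl, 60 °C) would then give 14, where the route resumes at step 11. This is held in reserve because a chromone with donor groups at C5 and C7 is a weak acceptor.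

**Step 7.** The 3,4-dimethoxyphenyl group stabilises the allyl cation, so the catalyst may re-ionise the branched ether. That would erode the enantiomeric purity and let the product drift to the linear ether. The very electron-rich aryloxide may also be allylated at its free ortho carbon instead of at oxygen. The fallback sets out from 6 and commercial 3-chloro-1-(3,4-dimethoxyphenyl)propan-1-one F4. Corey–Bakshi–Shibata reduction ((S)-2-methyl-CBS-oxazaborolidine, BH3·SMe2, THF) would give (R)-3-chloro-1-(3,4-dimethoxyphenyl)propan-1-ol F5. Mitsunobu coupling with 6 (PPh3, DIAD, toluene, −20 °C) would give, with inversion, 2-(benzyloxy)-5-{[(1S)-3-chloro-1-(3,4-dimethoxyphenyl)propyl]oxy}-1,3-dimethoxy-4-vinylbenzene F6; the electron-rich carbinol may lose some enantiomeric purity here. Displacement with PhSeNa (from (PhSe)2 and NaBH4, EtOH) would give 2-(benzyloxy)-5-{[(1S)-1-(3,4-dimethoxyphenyl)-3-(phenylselanyl)propyl]oxy}-1,3-dimethoxy-4-vinylbenzene F7. Oxidation with H2O2 (THF, 0 °C) would give the selenoxide 2-(benzyloxy)-5-{[(1S)-1-(3,4-dimethoxyphenyl)-3-(phenylseleninyl)propyl]oxy}-1,3-dimethoxy-4-vinylbenzene F8, whose syn-elimination at room temperature returns the route to 11.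

**Step 9.** Peroxyl radicals may abstract the doubly activated C2 hydrogen and start over-oxidation of ring C. The chromene may racemise by light-induced electrocyclic ring opening if the reaction is slow. The acid-labile C4 alcohol may ionise on isolation. The fallback replaces the radical hydration by a polar one and sets out from 12. Copper hydride-catalysed Markovnikov hydroboration (CuCl, NaOt-Bu, 1,2-bis(diphenylphosphino)benzene, pinacolborane, THF, rt) would place copper, then boron, on benzylic C4. This would give (2S)-6-(benzyloxy)-2-(3,4-dimethoxyphenyl)-5,7-dimethoxy-4-(4,4,5,5-tetramethyl-1,3,2-dioxaborolan-2-yl)chromane F9. Oxidation with NaBO3·4H2O in THF/H2O returns the route to 13.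

**Step 4.** The aldehyde is deactivated as its phenoxide and may olefinate slowly. The electron-rich vinylphenol may oligomerise through protonation during isolation. The fallback reverses the order of olefination and etherification and sets out from 5. The lithium salt of 5 and carbonate 10, under the iridium conditions of step 7, would give (S)-3-(benzyloxy)-6-{[1-(3,4-dimethoxyphenyl)prop-2-en-1-yl]oxy}-2,4-dimethoxybenzaldehyde F10. Wittig methylenation (Ph3PCH3Br, KOt-Bu, THF, −78 to 0 °C) returns the route to 11. The price is a less nucleophilic aryloxide in the iridium step.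

## Further compounds

F1 | step 8 | 1-[3-(benzyloxy)-6-hydroxy-2,4-dimethoxyphenyl]ethan-1-one | CC(=O)c1c(O)cc(OC)c(OCc2ccccc2)c1OC
F2 | step 8 | (E)-1-[3-(benzyloxy)-6-hydroxy-2,4-dimethoxyphenyl]-3-(dimethylamino)prop-2-en-1-one | CN(C)/C=C/C(=O)c1c(O)cc(OC)c(OCc2ccccc2)c1OC
F3 | step 8 | 6-(benzyloxy)-5,7-dimethoxy-4H-chromen-4-one | COc1cc2occc(=O)c2c(OC)c1OCc1ccccc1
F4 | step 7 | 3-chloro-1-(3,4-dimethoxyphenyl)propan-1-one | COc1ccc(C(=O)CCCl)cc1OC
F5 | step 7 | (R)-3-chloro-1-(3,4-dimethoxyphenyl)propan-1-ol | COc1ccc([C@H](O)CCCl)cc1OC
F6 | step 7 | 2-(benzyloxy)-5-{[(1S)-3-chloro-1-(3,4-dimethoxyphenyl)propyl]oxy}-1,3-dimethoxy-4-vinylbenzene | ClCC[C@H](Oc1cc(OC)c(OCc2ccccc2)c(OC)c1C=C)c1ccc(OC)c(OC)c1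
F7 | step 7 | 2-(benzyloxy)-5-{[(1S)-1-(3,4-dimethoxyphenyl)-3-(phenylselanyl)propyl]oxy}-1,3-dimethoxy-4-vinylbenzene | c1ccccc1[Se]CC[C@H](Oc1cc(OC)c(OCc2ccccc2)c(OC)c1C=C)c1ccc(OC)c(OC)c1
F8 | step 7 | 2-(benzyloxy)-5-{[(1S)-1-(3,4-dimethoxyphenyl)-3-(phenylseleninyl)propyl]oxy}-1,3-dimethoxy-4-vinylbenzene | O=[Se](CC[C@H](Oc1cc(OC)c(OCc2ccccc2)c(OC)c1C=C)c1ccc(OC)c(OC)c1)c1ccccc1
F9 | step 9 | (2S)-6-(benzyloxy)-2-(3,4-dimethoxyphenyl)-5,7-dimethoxy-4-(4,4,5,5-tetramethyl-1,3,2-dioxaborolan-2-yl)chromane, both C4 epimers | COc1ccc([C@@H]2CC(B3OC(C)(C)C(C)(C)O3)c3c(cc(OC)c(OCc4ccccc4)c3OC)O2)cc1OC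
F10 | step 4 | (S)-3-(benzyloxy)-6-{[1-(3,4-dimethoxyphenyl)prop-2-en-1-yl]oxy}-2,4-dimethoxybenzaldehyde | C=C[C@H](Oc1cc(OC)c(OCc2ccccc2)c(OC)c1C=O)c1ccc(OC)c(OC)c1
A1 | alternative 1 | (S)-6-(benzyloxy)-2-(3,4-dimethoxyphenyl)-5,7-dihydroxychroman-4-one | COc1ccc([C@@H]2CC(=O)c3c(cc(O)c(OCc4ccccc4)c3O)O2)cc1OC
A2 | alternative 1 | methyl 2-(benzyloxy)-4-[(6S)-6-(3,4-dimethoxyphenyl)-4-oxo-5,6-dihydro-4H-pyran-2-yl]-3-oxobutanoate | COc1ccc([C@@H]2CC(=O)C=C(CC(=O)C(OCc3ccccc3)C(=O)OC)O2)cc1OC
A3 | alternative 2 | (2S,4S)-6-(benzyloxy)-4-(tert-butyldimethylsilyloxy)-2-(3,4-dimethoxyphenyl)-5,7-dimethoxychromane | COc1ccc([C@@H]2C[C@H](O[Si](C)(C)C(C)(C)C)c3c(cc(OC)c(OCc4ccccc4)c3OC)O2)cc1OC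
A4 | alternative 2 | (1S,3S)-3-[3-(benzyloxy)-6-bromo-2,4-dimethoxyphenyl]-3-(tert-butyldimethylsilyloxy)-1-(3,4-dimethoxyphenyl)propan-1-ol | COc1ccc([C@@H](O)C[C@H](O[Si](C)(C)C(C)(C)C)c2c(Br)cc(OC)c(OCc3ccccc3)c2OC)cc1OC
A5 | alternative 3 | (2S,4S)-6-(benzyloxy)-2-(3,4-dimethoxyphenyl)-4,5,7-trimethoxychromane | COc1ccc([C@@H]2C[C@H](OC)c3c(cc(OC)c(OCc4ccccc4)c3OC)O2)cc1OC
A6 | alternative 3 | 3,4-dimethoxystyrene | C=Cc1ccc(OC)c(OC)c1
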